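(Readings and results come from a simulation for an exercise.)

The trap in this row is to expect that more second end groups leave more links at the end. Links are an intermediate that also gets lost, so what you find at 30 h depends on how far each flask has passed its peak.

| setting | green | violet | spring | noon | midnight | winter |
|---|---|---|---|---|---|---|
| first end groups | 1 M | 1 M | 1.0 M | 1.0 M | 1.0 M | 1.0 M |
| second end groups | 0.49 M | 2.4 M | 0.400 M | 0.600 M | 1.00 M | 1.50 M |
| remark | run made earlier | run made earlier |  |  |  |  |
| time |  |  | 30 h | 30 h | 30 h | 30 h |

| green: time / h | green: links / % | violet: time / h | violet: links / % |
|---|---|---|---|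
| 1.50 | 3 | 1.00 | 11 |
| 2.50 | 6 | 3.00 | 25 |
| 4.00 | 11 | 6.00 | 34 |
| 6.00 | 8 | 10.0 | 37 |
| 10.0 | 12 | 12.0 | 34 |
| 15.0 | 17 | 15.0 | 31 |
| 20.0 | 18 | 20.0 | 25 |

(standard deviation of a reading: 1.5 percentage points)

- steps under discussion: links + released group -> side product; first end groups + second end groups <-> links + released group; second end groups + links -> over-reaction product; first end groups <-> dormant form
- "hardly changes" means that all values lie within two and a half points (for a concentration: within two and a half percent of the largest)

- [links] at the end for spring, noon, midnight, winter, in this order
- how the row runs (hardly changes / falls all the way / rises all the way / rises, then falls / falls, then rises)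

You take over the flasks, and here is what I expect you to find. Green shows 3% after 1.50 h and violet 11% after 1.00 h, so I let the clock run with the charge of second end groups. Violet's highest reading is 37% at 10.0 h, and since it carries a scatter of 1.5 percentage points, I take it only as a rough mark of the peak, which on that clock puts the winter peak near 16.0 h and the midnight peak near 24.0 h. For the loss I use the fall life, the mean height of the links past the peak divided by their mean loss per hour, which violet's readings give as 25.8 h. Replacing the curve by its mean costs little, since the exponential through the same two readings gives 25.5 h. Scaled by charge, the fall life is 41.3 h in winter and 62.0 h in midnight. Taking violet's highest reading as the peak height in both, I reckon 0.336 M for midnight and 0.264 M for winter, so I expect winter below midnight. Green stands at 18% at 20.0 h, so I put the two leaner flasks below midnight, and the row rises, then falls. Leave the charges alone, and do not take a late winter sample for the peak.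

The forecast differs: 0.21 M, 0.27 M, 0.34 M, 0.35 M, rises all the way, with the words “winter could tip over, but it probably stays just above midnight”.

The flasks give 0.156 M, 0.185 M, 0.207 M and 0.200 M, so the row rises, then falls, and my two heights stand above what the flasks hold.

    links + released group → side product (k = 0.00260 L mol⁻¹ min⁻¹)
    first end groups + second end groups ⇌ links + released group (K = 2.70, k = 8.40 × 10⁻⁴ L mol⁻¹ min⁻¹)
    second end groups + links → over-reaction product (k = 2.80 × 10⁻⁴ L mol⁻¹ min⁻¹)
    first end groups ⇌ dormant form (K = 1.30, k = 1.30 × 10⁻⁴ min⁻¹)

In spring, links are made 3.89 times as fast as they are used up at 8.70 h. By 30.0 h that ratio has dropped to 0.749, so spring is losing links on balance at the asked time. Between 15.0 h and 30.0 h, the winter heights give a fall life of 39.1 h, against 41.3 h scaled from violet. The midnight heights over the same hours give 67.5 h, against 62.0 h.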